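**Retrosynthetic overview**
- The target is a tridepside A–B–C. In rings B and C, the C1–C6 edge (the ester-bearing carbon and the methyl-bearing carbon) is the α,β-pair of a but-2-ynoate, and C2–C5 with oxygens on C2 and C4 is an acetoacetate-derived 1,3-dioxygenated diene.
- Ring C is disconnected by a retro-[4+2] to the AB aryl but-2-ynoate and the bis(silyloxy)diene. Ring B is disconnected in the same way to the ring A aryl but-2-ynoate.
- Each depside ester is made from linear but-2-ynoic acid and a free phenol before its arene exists, so no di-ortho-substituted benzoic acid has to be acylated onto a phenol.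
- Ring A comes from methyl orsellinate (benzylation, methylation, debenzylation). Order of rings: A (purchased), B (step 7), C (step 9).

Key step: step 7

Remark: the target has no stereogenic centre or hindered axis and is achiral, so no step needs stereocontrol. The Z descriptor of diene 9 is lost in the products.

**Route**

Step 1
Reactants: 1 methyl orsellinate (methyl 2,4-dihydroxy-6-methylbenzoate)
Product: 2 methyl 4-(benzyloxy)-2-hydroxy-6-methylbenzoate
Conditions: BnBr (1.05 equiv), K2CO3 (1.1 equiv), acetone, reflux
Reagents that add atoms: benzyl bromide, BrCc1ccccc1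
Why: Williamson etherification; the 2-OH is hydrogen-bonded to the ester carbonyl and less acidic, so one equivalent of benzyl bromide should alkylate only the free 4-OH.

Step 2
Reactants: 2 methyl 4-(benzyloxy)-2-hydroxy-6-methylbenzoate
Product: 3 methyl 4-(benzyloxy)-2-methoxy-6-methylbenzoate
Conditions: MeI (3 equiv), K2CO3 (2 equiv), DMF, 50 °C
Reagents that add atoms: iodomethane, CI
Why: Williamson O-methylation of the remaining chelated phenol, which needs the more forcing DMF conditions but has no competing nucleophile left.

Step 3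
Reactants: 3 methyl 4-(benzyloxy)-2-methoxy-6-methylbenzoate
Product: 4 methyl 4-hydroxy-2-methoxy-6-methylbenzoate
Conditions: H2 (1 atm), 10% Pd/C, EtOAc, rt
Reagents that add atoms: none
Why: Hydrogenolysis of the benzyl aryl ether over Pd/C, which should leave the methyl ester and the methyl ether untouched.

Step 4
Reactants: 4 methyl 4-hydroxy-2-methoxy-6-methylbenzoate; 5 but-2-ynoic acid
Product: 6 methyl 4-(but-2-ynoyloxy)-2-methoxy-6-methylbenzoate
Conditions: DCC (1.1 equiv), DMAP (5 mol%), CH2Cl2, 0 °C to rt
Reagents that add atoms: none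
Why: Steglich esterification of a linear, unhindered acid with a free phenol, the usual way to aryl but-2-ynoates.

Step 5
Reactants: 7 methyl acetoacetate
Product: 8 methyl 3-(trimethylsilyloxy)but-2-enoate (drawn as E; an E/Z mixture serves equally)
Conditions: TMSCl, Et3N, hexane, rt
Reagents that add atoms: chlorotrimethylsilane, C[Si](C)(C)Cl
Why: Silyl enol ether formation from the enolisable β-keto ester; the geometry does not matter because this double bond becomes the C2–C3 single bond of the diene.

Step 6
Reactants: 8 methyl 3-(trimethylsilyloxy)but-2-enoate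
Product: 9 1-methoxy-1,3-bis(trimethylsilyloxy)buta-1,3-diene
Conditions: LDA, THF, −78 °C; then TMSCl, −78 to 0 °C
Reagents that add atoms: chlorotrimethylsilane, C[Si](C)(C)Cl
Why: γ-Deprotonation of the vinylogous ester with LDA gives the extended dienolate, which is trapped on oxygen by TMSCl to give the bis(silyloxy)diene.

Step 7
Reactants: 6 methyl 4-(but-2-ynoyloxy)-2-methoxy-6-methylbenzoate; 9 1-methoxy-1,3-bis(trimethylsilyloxy)buta-1,3-diene
Product: 12 methyl 4-[(2,4-dihydroxy-6-methylbenzoyl)oxy]-2-methoxy-6-methylbenzoate (AB diol), via cycloadduct 10 (not isolated), via bis(trimethylsilyl) ether 11 (not isolated)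
Conditions: 9 (2.5 equiv), PhMe (1 M), sealed tube, 110–130 °C; then 1 M HCl, THF, 0 °C to rt
Reagents that add atoms: none
Why: This is a Diels–Alder reaction of a 1,3-dioxygenated silyloxydiene with an alkynoate followed by eliminative aromatization, the known route to resorcylates; the cycloaddition is concerted but asynchronous, the C5'–C6' bond (diene CH2 to the methyl-bearing β-carbon) running ahead of the C1'–C2' bond (ketene acetal carbon to the α-carbon). Ring B is closed by this intermolecular [4+2] cycloaddition, which makes both new ring bonds in one event and gives 1,4-cyclohexadiene 10 with a mixed methyl silyl ketal at C2'. Adduct 10 should lose methanol across the ring (C2'–OMe and C5'–H, a 1,4-elimination) to give the aromatic bis-silyl ether 11, and dilute acid then frees both phenols. The only stereocentre formed, the ketal carbon C2' of 10, is racemic and is erased on aromatization. The step needs regiocontrol, which the matched polarization supplies (largest HOMO coefficient on the diene CH2 terminus, largest LUMO coefficient on the ynoate β-carbon), so the oxygens fall on C2' and C4' and the methyl on C6'. It also needs cycloaddition to outrun attack of the diene on the aryl ester carbonyl, for which the absence of a Lewis acid and the conjugation of that carbonyl with the alkyne are relied on.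

Step 8
Reactants: 12 AB diol; 5 but-2-ynoic acid
Product: 13 methyl 4-{[4-(but-2-ynoyloxy)-2-hydroxy-6-methylbenzoyl]oxy}-2-methoxy-6-methylbenzoate (AB ynoate)
Conditions: DCC (1.05 equiv), DMAP (5 mol%), CH2Cl2, −10 to 0 °C
Reagents that add atoms: none
Why: Steglich esterification; the 2'-OH is hydrogen-bonded to the depside carbonyl and flanked by it, so the free 4'-OH should be acylated selectively by the unhindered acid at low temperature.

Step 9
Reactants: 13 AB ynoate; 9 1-methoxy-1,3-bis(trimethylsilyloxy)buta-1,3-diene
Product: 17 methyl 4-({4-[(2,4-dihydroxy-6-methylbenzoyl)oxy]-2-hydroxy-6-methylbenzoyl}oxy)-2-methoxy-6-methylbenzoate (target), via 2'-O-trimethylsilyl ether 14 (not isolated), via cycloadduct 15 (not isolated), via tris(trimethylsilyl) ether 16 (not isolated)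
Conditions: BSA (1.2 equiv), PhMe, 60 °C; then 9 (3 equiv), sealed tube, 110–130 °C; then 1 M HCl, THF, 0 °C to rt
Reagents that add atoms: none
Why: The same Diels–Alder/eliminative aromatization as in step 7 with the same polarity-controlled regiochemistry closes ring C; silylating the chelated 2'-OH first with BSA keeps it from protonating the ketene acetal diene, and the dilute acid work-up should remove all three silyl groups without cleaving the aryl ester links.

**Compound list**
1 | methyl orsellinate (methyl 2,4-dihydroxy-6-methylbenzoate) | COC(=O)c1c(C)cc(O)cc1O | starting material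
2 | methyl 4-(benzyloxy)-2-hydroxy-6-methylbenzoate | COC(=O)c1c(C)cc(OCc2ccccc2)cc1O | intermediate
3 | methyl 4-(benzyloxy)-2-methoxy-6-methylbenzoate | COC(=O)c1c(C)cc(OCc2ccccc2)cc1OC | intermediate
4 | methyl 4-hydroxy-2-methoxy-6-methylbenzoate | COC(=O)c1c(C)cc(O)cc1OC | intermediate
5 | but-2-ynoic acid | CC#CC(=O)O | starting material
6 | methyl 4-(but-2-ynoyloxy)-2-methoxy-6-methylbenzoate | COC(=O)c1c(C)cc(OC(=O)C#CC)cc1OC | intermediate
7 | methyl acetoacetate | COC(=O)CC(C)=O | starting material
8 | methyl (E)-3-(trimethylsilyloxy)but-2-enoate | C/C(O[Si](C)(C)C)=C\C(=O)OC | intermediate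
9 | (Z)-1-methoxy-1,3-bis(trimethylsilyloxy)buta-1,3-diene | CO/C(O[Si](C)(C)C)=C/C(O[Si](C)(C)C)=C | intermediate
10 | ring B cycloadduct, racemic at the ketal carbon: 4-methoxycarbonyl-3-methoxy-5-methylphenyl 6-methoxy-2-methyl-4,6-bis(trimethylsilyloxy)cyclohexa-1,4-diene-1-carboxylate | COC(=O)c1c(C)cc(OC(=O)C2=C(C)CC(O[Si](C)(C)C)=CC2(OC)O[Si](C)(C)C)cc1OC | intermediate
11 | AB diol bis(trimethylsilyl) ether | COC(=O)c1c(C)cc(OC(=O)c2c(C)cc(O[Si](C)(C)C)cc2O[Si](C)(C)C)cc1OC | intermediate
12 | AB diol, methyl 4-[(2,4-dihydroxy-6-methylbenzoyl)oxy]-2-methoxy-6-methylbenzoate | COC(=O)c1c(C)cc(OC(=O)c2c(C)cc(O)cc2O)cc1OC | intermediate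
13 | AB ynoate, methyl 4-{[4-(but-2-ynoyloxy)-2-hydroxy-6-methylbenzoyl]oxy}-2-methoxy-6-methylbenzoate | COC(=O)c1c(C)cc(OC(=O)c2c(C)cc(OC(=O)C#CC)cc2O)cc1OC | intermediate
14 | 2'-O-trimethylsilyl ether of 13 | COC(=O)c1c(C)cc(OC(=O)c2c(C)cc(OC(=O)C#CC)cc2O[Si](C)(C)C)cc1OC | intermediate
15 | ring C cycloadduct of 14, racemic at the ketal carbon | COC(=O)c1c(C)cc(OC(=O)c2c(C)cc(OC(=O)C3=C(C)CC(O[Si](C)(C)C)=CC3(OC)O[Si](C)(C)C)cc2O[Si](C)(C)C)cc1OC | intermediate
16 | tris(trimethylsilyl) ether of the target | COC(=O)c1c(C)cc(OC(=O)c2c(C)cc(OC(=O)c3c(C)cc(O[Si](C)(C)C)cc3O[Si](C)(C)C)cc2O[Si](C)(C)C)cc1OC | intermediate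
17 | CNP0503951.0, methyl 4-({4-[(2,4-dihydroxy-6-methylbenzoyl)oxy]-2-hydroxy-6-methylbenzoyl}oxy)-2-methoxy-6-methylbenzoate | COC(=O)c1c(C)cc(OC(=O)c2c(C)cc(OC(=O)c3c(C)cc(O)cc3O)cc2O)cc1OC | target

**Step count**
Total: 9 steps. Longest linear sequence: 7 steps (1, 2, 3, 4, 7, 8, 9); the diene branch (steps 5 and 6) joins at step 7 and is used again in step 9.

**Steps most likely to fail**

1. Step 7. The β-methyl ynoate is a weak dienophile, so the cycloaddition may be slow enough that the diene decomposes or transfers silicon at the temperature needed, or the diene may attack the aryl ester carbonyl and release phenol 4. Fallback, setting out from 4 and returning at 12: ring B would be brought in preformed. Methyl orsellinate 1 would be dibenzylated (BnBr, K2CO3, DMF, 70 °C) to methyl 2,4-bis(benzyloxy)-6-methylbenzoate F1 and saponified (KOH, DMSO/H2O, 90 °C) to 2,4-bis(benzyloxy)-6-methylbenzoic acid F2. F2 would be joined to phenol 4 through its mixed trifluoroacetic anhydride (TFAA, PhMe, rt), the classical depside coupling, to give methyl 4-{[2,4-bis(benzyloxy)-6-methylbenzoyl]oxy}-2-methoxy-6-methylbenzoate F3. Hydrogenolysis (H2, Pd/C, EtOAc) would then give AB diol 12.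

2. Step 9. The same weak dienophile now sits on a substrate with two aryl ester links. Incomplete silylation of the chelated 2'-OH would protonate the diene, and prolonged heating or the acid work-up could cause acyl transfer or cleavage at the A–B ester. Fallback, setting out from 12 and returning at 17: AB diol 12 would be acylated at its free 4'-OH with 2,4-bis(benzyloxy)-6-methylbenzoic acid F2 (prepared as above; TFAA, PhMe, rt) to give methyl 4-[(4-{[2,4-bis(benzyloxy)-6-methylbenzoyl]oxy}-2-hydroxy-6-methylbenzoyl)oxy]-2-methoxy-6-methylbenzoate F4. Hydrogenolysis (H2, Pd/C, EtOAc) would give target 17.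

3. Step 8. Acylation may also occur at the 2'-OH, and DMAP may isomerize or add to the activated but-2-ynoate before it reaches the phenol. Fallback, setting out from 12 (with 5) and returning at 13: the carbodiimide and the nucleophilic catalyst would be replaced by a preformed acyl halide and a hindered base. But-2-ynoic acid 5 would be converted with (COCl)2 and catalytic DMF in CH2Cl2 at 0 °C into but-2-ynoyl chloride F5, which would be added to 12 and 2,6-lutidine in CH2Cl2 at −40 °C, where only the unchelated 4'-OH should react, to give AB ynoate 13.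

Further compounds
F1 | step 7 | methyl 2,4-bis(benzyloxy)-6-methylbenzoate | COC(=O)c1c(C)cc(OCc2ccccc2)cc1OCc1ccccc1
F2 | step 7 | 2,4-bis(benzyloxy)-6-methylbenzoic acid | OC(=O)c1c(C)cc(OCc2ccccc2)cc1OCc1ccccc1
F3 | step 7 | methyl 4-{[2,4-bis(benzyloxy)-6-methylbenzoyl]oxy}-2-methoxy-6-methylbenzoate | COC(=O)c1c(C)cc(OC(=O)c2c(C)cc(OCc3ccccc3)cc2OCc2ccccc2)cc1OC
F4 | step 9 | methyl 4-[(4-{[2,4-bis(benzyloxy)-6-methylbenzoyl]oxy}-2-hydroxy-6-methylbenzoyl)oxy]-2-methoxy-6-methylbenzoate | COC(=O)c1c(C)cc(OC(=O)c2c(C)cc(OC(=O)c3c(C)cc(OCc4ccccc4)cc3OCc3ccccc3)cc2O)cc1OC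
F5 | step 8 | but-2-ynoyl chloride | CC#CC(=O)Cl
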